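**Plan**

1. Retrosynthetic cuts: ring C of the flavonol is opened at O1–C2 and the C3 hydroxyl is removed (oxidative cyclisation of a 2'-hydroxychalcone). The chalcone C=C is then cut to an aryl aldehyde and an acetophenone. Next come the aryl C–O bond of the dioxane ring between C4' of ring B and the oxygen on the guaiacyl-bearing carbon, the C–C bond between the two sp3 dioxane carbons (aldol), and last the O–CH2 bond of an aryloxyacetyl unit.
2. Enabling feature: C4' of ring B is para to C1', the carbon bonded to C2 of pyranone ring C. The future C2 is carried on C1' as a nitrile, which makes a C4'–F bond an SNAr site; the ether carbon C3' (meta to the nitrile) stays inert.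
3. Forward order: phenol O-alkylation, Evans syn-aldol (joins the two future dioxane carbons), reductive auxiliary removal, primary O-tritylation, SNAr closure of the dioxane ring, nitrile to aldehyde, Claisen–Schmidt condensation, Algar–Flynn–Oyamada closure of ring C, hydrogenolysis.
4. Stereochemistry: both centres come from the (S)-4-benzyloxazolidinone-controlled syn-aldol (threo 1R,2R diol after reduction). The ring closure breaks no bond at either carbon, so threo becomes the trans-(2R,3R) benzodioxane, and no later step touches these centres.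

Key step: step 6

Assumption: the acetophenone partner 1-[2,4-bis(benzyloxy)-6-hydroxyphenyl]ethan-1-one is taken as a catalogue compound.

**Route**

Step 1
Reactants: 1 (S)-4-benzyl-1,3-oxazolidin-2-one; 2 bromoacetyl bromide
Product: 4 (S)-4-benzyl-3-(bromoacetyl)-1,3-oxazolidin-2-one, via lithium oxazolidinide 3 (not isolated)
Conditions: n-BuLi, THF, −78 °C; then 2, −78 to 0 °C
Reagents that add atoms: none
Why: N-acylation of the lithiated oxazolidinone by the acyl bromide (imide formation) is fast at −78 °C and selective for the acyl over the alkyl bromide, and the auxiliary stereocentre is not involved.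

Step 2
Reactants: 4 (S)-4-benzyl-3-(bromoacetyl)-1,3-oxazolidin-2-one; 5 4-fluoro-3-hydroxybenzonitrile
Product: 6 (S)-4-benzyl-3-[2-(5-cyano-2-fluorophenoxy)acetyl]-1,3-oxazolidin-2-one
Conditions: K2CO3, acetone, rt
Reagents that add atoms: none
Why: Williamson ether synthesis (SN2) of the acidic phenoxide on the highly reactive α-bromo imide should proceed under carbonate conditions far too mild to start SNAr at the C–F bond or to cleave the imide.

Step 3
Reactants: 6 (S)-4-benzyl-3-[2-(5-cyano-2-fluorophenoxy)acetyl]-1,3-oxazolidin-2-one; 7 4-(benzyloxy)-3-methoxybenzaldehyde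
Product: 9 (S)-4-benzyl-3-[(2S,3R)-3-[4-(benzyloxy)-3-methoxyphenyl]-2-(5-cyano-2-fluorophenoxy)-3-hydroxypropanoyl]-1,3-oxazolidin-2-one, via Z-boron enolate 8 (not isolated)
Conditions: Bu2BOTf, iPr2NEt, CH2Cl2, −78 to 0 °C; then 7, −78 to 0 °C; then pH 7 buffer, MeOH, 30% H2O2, 0 °C
Reagents that add atoms: none
Why: Evans syn-aldol reaction, in which the Z boron enolate 8 adds to the aldehyde through a chair Zimmerman–Traxler transition state on the face away from the benzyl group of the dipole-opposed (S)-auxiliary, so that C2 (S) and C3 (R) are set together as the syn adduct that corresponds to the threo diol.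

Step 4
Reactants: 9 (S)-4-benzyl-3-[(2S,3R)-3-[4-(benzyloxy)-3-methoxyphenyl]-2-(5-cyano-2-fluorophenoxy)-3-hydroxypropanoyl]-1,3-oxazolidin-2-one
Product: 10 3-{[(1R,2R)-1-[4-(benzyloxy)-3-methoxyphenyl]-1,3-dihydroxypropan-2-yl]oxy}-4-fluorobenzonitrile
Conditions: NaBH4, THF/H2O, 0 °C to rt
Reagents that add atoms: none
Why: Reductive cleavage of the N-acyloxazolidinone by hydride attack on the activated exocyclic carbonyl should release the primary alcohol and the auxiliary while nitrile, aryl fluoride and both stereocentres stay untouched (the descriptor of C2 changes from S to R only because the priorities change).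

Step 5
Reactants: 10 3-{[(1R,2R)-1-[4-(benzyloxy)-3-methoxyphenyl]-1,3-dihydroxypropan-2-yl]oxy}-4-fluorobenzonitrile
Product: 11 3-{[(1R,2R)-1-[4-(benzyloxy)-3-methoxyphenyl]-1-hydroxy-3-(trityloxy)propan-2-yl]oxy}-4-fluorobenzonitrile
Conditions: TrCl, Et3N, DMAP (cat.), CH2Cl2, rt
Reagents that add atoms: trityl chloride, ClC(c1ccccc1)(c1ccccc1)c1ccccc1
Why: Sterically controlled tritylation (SN1-type etherification) should take only the primary hydroxyl, leaving the benzylic hydroxyl as the sole nucleophile for ring closure and installing a base-stable group that, unlike a silyl ether, cannot migrate to a neighbouring alkoxide.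

Step 6
Reactants: 11 3-{[(1R,2R)-1-[4-(benzyloxy)-3-methoxyphenyl]-1-hydroxy-3-(trityloxy)propan-2-yl]oxy}-4-fluorobenzonitrile
Product: 13 (2R,3R)-2-[4-(benzyloxy)-3-methoxyphenyl]-3-[(trityloxy)methyl]-2,3-dihydro-1,4-benzodioxine-6-carbonitrile, via potassium alkoxide 12 (not isolated)
Conditions: KN(SiMe3)2, THF, −78 °C to rt
Reagents that add atoms: none
Why: Deprotonation of the benzylic hydroxyl gives potassium alkoxide 12, which adds to the fluorine-bearing carbon para to the nitrile to form a Meisenheimer complex with its charge delocalised onto the cyano nitrogen, and loss of fluoride restores the aromatic ring (addition–elimination, SNAr). The closest known reaction type is the intramolecular SNAr etherification of alkoxides onto 4-fluorobenzonitriles and 2-fluoroaryl ethers used to make chromans and 1,4-benzodioxanes. The dioxane ring closes in a 6-exo-trig mode, the alkoxide oxygen becoming O1 and the attacked carbon C8a of the 2,3-dihydro-1,4-benzodioxine. No new stereocentre is formed and no bond to either carbinol carbon is broken, so the threo 1R,2R centres from the aldol are carried over with retention and become the trans-2R,3R ring. The step needs chemoselectivity for the benzylic oxygen, which the trityl ether on the primary hydroxyl secures, and site selectivity for C–F over ipso attack at the ether-bearing carbon (a Smiles-type aryl shift), which is secured because only the C–F carbon is para to the nitrile and carries a leaving group. The benzodioxane regiochemistry (guaiacyl-bearing carbon on the oxygen para to the future chromone) is thereby fixed by construction.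

Step 7
Reactants: 13 (2R,3R)-2-[4-(benzyloxy)-3-methoxyphenyl]-3-[(trityloxy)methyl]-2,3-dihydro-1,4-benzodioxine-6-carbonitrile
Product: 15 (2R,3R)-2-[4-(benzyloxy)-3-methoxyphenyl]-3-[(trityloxy)methyl]-2,3-dihydro-1,4-benzodioxine-6-carbaldehyde, via N-aluminio aldimine 14 (not isolated)
Conditions: iBu2AlH, CH2Cl2, −78 °C; then aq. Rochelle salt, rt
Reagents that add atoms: water, O
Why: Partial reduction of the nitrile by one hydride of iBu2AlH should stop at the N-aluminio aldimine 14, which is hydrolysed on aqueous work-up to the aldehyde (nitrile-to-aldehyde reduction), with the ethers and the ring stereocentres inert.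

Step 8
Reactants: 15 (2R,3R)-2-[4-(benzyloxy)-3-methoxyphenyl]-3-[(trityloxy)methyl]-2,3-dihydro-1,4-benzodioxine-6-carbaldehyde; 16 1-[2,4-bis(benzyloxy)-6-hydroxyphenyl]ethan-1-one
Product: 17 (E)-1-[2,4-bis(benzyloxy)-6-hydroxyphenyl]-3-{(2R,3R)-2-[4-(benzyloxy)-3-methoxyphenyl]-3-[(trityloxy)methyl]-2,3-dihydro-1,4-benzodioxin-6-yl}prop-2-en-1-one
Conditions: KOH (50% aq.), EtOH/THF, rt
Reagents that add atoms: none
Why: Claisen–Schmidt condensation (crossed aldol addition of the methyl ketone enolate to the non-enolisable aldehyde, then E1cB dehydration) should give the E-chalcone, and the dioxane stereocentres carry no acidic hydrogen.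

Step 9
Reactants: 17 (E)-1-[2,4-bis(benzyloxy)-6-hydroxyphenyl]-3-{(2R,3R)-2-[4-(benzyloxy)-3-methoxyphenyl]-3-[(trityloxy)methyl]-2,3-dihydro-1,4-benzodioxin-6-yl}prop-2-en-1-one
Product: 19 5,7-bis(benzyloxy)-2-{(2R,3R)-2-[4-(benzyloxy)-3-methoxyphenyl]-3-[(trityloxy)methyl]-2,3-dihydro-1,4-benzodioxin-6-yl}-3-hydroxy-4H-chromen-4-one, via trans-dihydroflavonol 18 (not isolated)
Conditions: 30% H2O2, NaOH (aq.), MeOH/THF, 0 °C to rt
Reagents that add atoms: hydrogen peroxide, OO
Why: Algar–Flynn–Oyamada reaction, in which alkaline hydrogen peroxide cyclises the 2'-hydroxychalcone oxidatively to the trans-dihydroflavonol 18 and dehydrogenates it in the same medium to the flavonol, closing ring C with the 3-hydroxyl in place; low temperature and excess peroxide are chosen to favour the six-membered closure over the aurone.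

Step 10
Reactants: 19 5,7-bis(benzyloxy)-2-{(2R,3R)-2-[4-(benzyloxy)-3-methoxyphenyl]-3-[(trityloxy)methyl]-2,3-dihydro-1,4-benzodioxin-6-yl}-3-hydroxy-4H-chromen-4-one
Product: 20 3,5,7-trihydroxy-2-[(2R,3R)-2-(4-hydroxy-3-methoxyphenyl)-3-(hydroxymethyl)-2,3-dihydro-1,4-benzodioxin-6-yl]-4H-chromen-4-one (2,3-dehydroisosilybin A)
Conditions: H2 (1 atm), Pd(OH)2 on carbon, THF/MeOH/AcOH, rt
Reagents that add atoms: none
Why: Catalytic hydrogenolysis should cleave the three O-benzyl ethers and, more slowly, the O-trityl ether, while the aryl methyl ether, the chromone and the hindered cyclic benzylic C–O bond of the dioxane ring are expected to survive.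

**Compound list**

1 | (S)-4-benzyl-1,3-oxazolidin-2-one | O=C1OC[C@H](Cc2ccccc2)N1 | starting material
2 | bromoacetyl bromide | O=C(Br)CBr | starting material
3 | lithium (S)-4-benzyl-2-oxo-1,3-oxazolidin-3-ide (not isolated) | [Li+].O=C1OC[C@H](Cc2ccccc2)[N-]1 | intermediate
4 | (S)-4-benzyl-3-(bromoacetyl)-1,3-oxazolidin-2-one | O=C(CBr)N1C(=O)OC[C@@H]1Cc2ccccc2 | intermediate
5 | 4-fluoro-3-hydroxybenzonitrile | N#Cc1ccc(F)c(O)c1 | starting material
6 | (S)-4-benzyl-3-[2-(5-cyano-2-fluorophenoxy)acetyl]-1,3-oxazolidin-2-one | O=C(COc1cc(C#N)ccc1F)N1C(=O)OC[C@@H]1Cc2ccccc2 | intermediate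
7 | 4-(benzyloxy)-3-methoxybenzaldehyde | COc1cc(C=O)ccc1OCc1ccccc1 | starting material
8 | Z dibutylboron enolate of 6 (not isolated) | CCCCB(CCCC)O/C(=C\Oc1cc(C#N)ccc1F)N1C(=O)OC[C@@H]1Cc2ccccc2 | intermediate
9 | (S)-4-benzyl-3-[(2S,3R)-3-[4-(benzyloxy)-3-methoxyphenyl]-2-(5-cyano-2-fluorophenoxy)-3-hydroxypropanoyl]-1,3-oxazolidin-2-one (syn aldol adduct) | COc1cc([C@@H](O)[C@@H](C(=O)N2C(=O)OC[C@@H]2Cc2ccccc2)Oc2cc(C#N)ccc2F)ccc1OCc1ccccc1 | intermediate
10 | 3-{[(1R,2R)-1-[4-(benzyloxy)-3-methoxyphenyl]-1,3-dihydroxypropan-2-yl]oxy}-4-fluorobenzonitrile (threo diol) | COc1cc([C@@H](O)[C@@H](CO)Oc2cc(C#N)ccc2F)ccc1OCc1ccccc1 | intermediate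
11 | 3-{[(1R,2R)-1-[4-(benzyloxy)-3-methoxyphenyl]-1-hydroxy-3-(trityloxy)propan-2-yl]oxy}-4-fluorobenzonitrile | COc1cc([C@@H](O)[C@@H](COC(c2ccccc2)(c2ccccc2)c2ccccc2)Oc2cc(C#N)ccc2F)ccc1OCc1ccccc1 | intermediate
12 | potassium alkoxide of 11 (not isolated) | [K+].COc1cc([C@@H]([O-])[C@@H](COC(c2ccccc2)(c2ccccc2)c2ccccc2)Oc2cc(C#N)ccc2F)ccc1OCc1ccccc1 | intermediate
13 | (2R,3R)-2-[4-(benzyloxy)-3-methoxyphenyl]-3-[(trityloxy)methyl]-2,3-dihydro-1,4-benzodioxine-6-carbonitrile (trans) | COc1cc([C@H]2Oc3ccc(C#N)cc3O[C@@H]2COC(c2ccccc2)(c2ccccc2)c2ccccc2)ccc1OCc1ccccc1 | intermediate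
14 | N-(diisobutylaluminio) aldimine of 15 (not isolated) | COc1cc([C@H]2Oc3ccc(C=N[Al](CC(C)C)CC(C)C)cc3O[C@@H]2COC(c2ccccc2)(c2ccccc2)c2ccccc2)ccc1OCc1ccccc1 | intermediate
15 | (2R,3R)-2-[4-(benzyloxy)-3-methoxyphenyl]-3-[(trityloxy)methyl]-2,3-dihydro-1,4-benzodioxine-6-carbaldehyde | COc1cc([C@H]2Oc3ccc(C=O)cc3O[C@@H]2COC(c2ccccc2)(c2ccccc2)c2ccccc2)ccc1OCc1ccccc1 | intermediate
16 | 1-[2,4-bis(benzyloxy)-6-hydroxyphenyl]ethan-1-one | CC(=O)c1c(O)cc(OCc2ccccc2)cc1OCc1ccccc1 | starting material
17 | (E)-1-[2,4-bis(benzyloxy)-6-hydroxyphenyl]-3-{(2R,3R)-2-[4-(benzyloxy)-3-methoxyphenyl]-3-[(trityloxy)methyl]-2,3-dihydro-1,4-benzodioxin-6-yl}prop-2-en-1-one | COc1cc([C@H]2Oc3ccc(/C=C/C(=O)c4c(O)cc(OCc5ccccc5)cc4OCc4ccccc4)cc3O[C@@H]2COC(c2ccccc2)(c2ccccc2)c2ccccc2)ccc1OCc1ccccc1 | intermediate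
18 | 5,7-bis(benzyloxy)-2-{(2R,3R)-2-[4-(benzyloxy)-3-methoxyphenyl]-3-[(trityloxy)methyl]-2,3-dihydro-1,4-benzodioxin-6-yl}-3-hydroxychroman-4-one (2,3-trans, both diastereomers, ring C centres left undefined; not isolated) | COc1cc([C@H]2Oc3ccc(C4Oc5cc(OCc6ccccc6)cc(OCc6ccccc6)c5C(=O)C4O)cc3O[C@@H]2COC(c2ccccc2)(c2ccccc2)c2ccccc2)ccc1OCc1ccccc1 | intermediate
19 | 5,7-bis(benzyloxy)-2-{(2R,3R)-2-[4-(benzyloxy)-3-methoxyphenyl]-3-[(trityloxy)methyl]-2,3-dihydro-1,4-benzodioxin-6-yl}-3-hydroxy-4H-chromen-4-one | COc1cc([C@H]2Oc3ccc(-c4oc5cc(OCc6ccccc6)cc(OCc6ccccc6)c5c(=O)c4O)cc3O[C@@H]2COC(c2ccccc2)(c2ccccc2)c2ccccc2)ccc1OCc1ccccc1 | intermediate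
20 | 3,5,7-trihydroxy-2-[(2R,3R)-2-(4-hydroxy-3-methoxyphenyl)-3-(hydroxymethyl)-2,3-dihydro-1,4-benzodioxin-6-yl]-4H-chromen-4-one | COc1cc([C@H]2Oc3ccc(-c4oc5cc(O)cc(O)c5c(=O)c4O)cc3O[C@@H]2CO)ccc1O | target

**Step count and risks**

Total step count: 10. Longest linear sequence: 10 steps (1 to 20).

Steps most likely to fail:

Step 9. The oxidative cyclisation may take the five-membered path through the α-carbon and give the aurone, which a 6'-alkoxy group on the chalcone is known to favour, or it may stall at the dihydroflavonol. The fallback separates ring closure from C3 oxygenation and sets out from 17. Oxidative cyclisation with catalytic I2 in DMSO at 110 °C should give 5,7-bis(benzyloxy)-2-{(2R,3R)-2-[4-(benzyloxy)-3-methoxyphenyl]-3-[(trityloxy)methyl]-2,3-dihydro-1,4-benzodioxin-6-yl}-4H-chromen-4-one F1. Epoxidation of its C2=C3 bond with dimethyldioxirane (acetone/CH2Cl2, 0 °C) should give the 2,3-epoxyflavanone F2. A trace of p-TsOH in CH2Cl2 at 0 °C should open and isomerise F2 to the flavonol, and the route is rejoined at 19.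

Step 10. Cleavage of the trityl ether may remain incomplete, or prolonged hydrogenation may open the benzylic C–O bond of the dioxane ring. The fallback replaces hydrogenolysis by Lewis-acid dealkylation and sets out from 19. BCl3 with pentamethylbenzene as cation scavenger (CH2Cl2, −78 °C, then MeOH and aqueous work-up) should remove the three benzyl groups and the trityl group while sparing the aryl methyl ether, and gives 20 directly. No new compound is made on this way (entry F0).

Step 6. Ring closure may be outrun by intermolecular substitution (oligomers) or by addition of the alkoxide to the nitrile, and tight ion pairing in THF may slow it. The fallback makes the same C–O bond by reductive elimination from palladium instead of addition–elimination and sets out from 4. Alkylation of commercial 4-bromo-3-hydroxybenzonitrile with 4 (K2CO3, acetone) should give (S)-4-benzyl-3-[2-(2-bromo-5-cyanophenoxy)acetyl]-1,3-oxazolidin-2-one F3. The operations of steps 3, 4 and 5 should then give in turn the syn-aldol adduct (S)-4-benzyl-3-[(2S,3R)-3-[4-(benzyloxy)-3-methoxyphenyl]-2-(2-bromo-5-cyanophenoxy)-3-hydroxypropanoyl]-1,3-oxazolidin-2-one F4, the threo diol 4-bromo-3-{[(1R,2R)-1-[4-(benzyloxy)-3-methoxyphenyl]-1,3-dihydroxypropan-2-yl]oxy}benzonitrile F5, and the trityl ether 4-bromo-3-{[(1R,2R)-1-[4-(benzyloxy)-3-methoxyphenyl]-1-hydroxy-3-(trityloxy)propan-2-yl]oxy}benzonitrile F6. Cyclisation of F6 with Pd(OAc)2, 2-(di-tert-butylphosphino)-1,1'-binaphthyl and Cs2CO3 in toluene at 70 °C (intramolecular Buchwald–Hartwig-type etherification, retention at both carbinol carbons) should rejoin the route at 13.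

**Further compounds**

F1 | step 9 | 5,7-bis(benzyloxy)-2-{(2R,3R)-2-[4-(benzyloxy)-3-methoxyphenyl]-3-[(trityloxy)methyl]-2,3-dihydro-1,4-benzodioxin-6-yl}-4H-chromen-4-one | COc1cc([C@H]2Oc3ccc(-c4cc(=O)c5c(OCc6ccccc6)cc(OCc6ccccc6)cc5o4)cc3O[C@@H]2COC(c2ccccc2)(c2ccccc2)c2ccccc2)ccc1OCc1ccccc1
F2 | step 9 | 2,3-epoxide of F1 (2,3-epoxyflavanone, epoxide centres left undefined) | COc1cc([C@H]2Oc3ccc(C45OC4C(=O)c4c(OCc6ccccc6)cc(OCc6ccccc6)cc4O5)cc3O[C@@H]2COC(c2ccccc2)(c2ccccc2)c2ccccc2)ccc1OCc1ccccc1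
F0 | step 10 | none | none
F3 | step 6 | (S)-4-benzyl-3-[2-(2-bromo-5-cyanophenoxy)acetyl]-1,3-oxazolidin-2-one | O=C(COc1cc(C#N)ccc1Br)N1C(=O)OC[C@@H]1Cc2ccccc2
F4 | step 6 | (S)-4-benzyl-3-[(2S,3R)-3-[4-(benzyloxy)-3-methoxyphenyl]-2-(2-bromo-5-cyanophenoxy)-3-hydroxypropanoyl]-1,3-oxazolidin-2-one | COc1cc([C@@H](O)[C@@H](C(=O)N2C(=O)OC[C@@H]2Cc2ccccc2)Oc2cc(C#N)ccc2Br)ccc1OCc1ccccc1
F5 | step 6 | 4-bromo-3-{[(1R,2R)-1-[4-(benzyloxy)-3-methoxyphenyl]-1,3-dihydroxypropan-2-yl]oxy}benzonitrile | COc1cc([C@@H](O)[C@@H](CO)Oc2cc(C#N)ccc2Br)ccc1OCc1ccccc1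
F6 | step 6 | 4-bromo-3-{[(1R,2R)-1-[4-(benzyloxy)-3-methoxyphenyl]-1-hydroxy-3-(trityloxy)propan-2-yl]oxy}benzonitrile | COc1cc([C@@H](O)[C@@H](COC(c2ccccc2)(c2ccccc2)c2ccccc2)Oc2cc(C#N)ccc2Br)ccc1OCc1ccccc1
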